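**Retrosynthetic overview**
- **Structural feature.** In each ring C1 carries the bridging oxygen. Ring A (anisole ring) has OMe on C2, Br on C3 and C5, and H on C6. Ring B (phenol ring) has OH on C2, Br on C3 and C5, and OMe on C6. The rings differ at one site only: ring B C2 bears OH where ring A C6 bears H, and both carbons are ortho to the bridging oxygen.
- **Key disconnection.** One carbonyl carbon placed between ring A C6 and ring B C2 gives the C2-symmetric 1,3,6,8-tetrabromo-4,5-dimethoxyxanthone. The target comes from a hydroxy acid by loss of CO2 at ring A C6. The hydroxy acid comes from a seven-membered lactone by hydrolysis. The lactone comes from the xanthone by Baeyer–Villiger insertion of one oxygen next to C9.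
- **Xanthone precursor.** It is traced back through O-methylation, fourfold bromination ortho and para to the OH groups of 4,5-dihydroxyxanthone, and demethylative cyclisation of 2,2',3,3'-tetramethoxybenzophenone, to lithiated veratrole and 2,3-dimethoxybenzaldehyde.
- **Ring order.** Both benzene rings are bought. The pyranone ring is closed in step 3, widened to the dioxepinone in step 6 and opened in step 7, so no cross-coupling is needed for the crowded diaryl ether.

Key step: step 6

Remark: the target has no stereocentre and rotation about the diaryl ether C–O bonds is taken as free, so no stereochemical control is needed at any stage.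

Step 1
Reactants: 1 veratrole (1,2-dimethoxybenzene); 2 2,3-dimethoxybenzaldehyde
Product: 4 bis(2,3-dimethoxyphenyl)methanol, via 2,3-dimethoxyphenyllithium 3 (not isolated)
Conditions: 1, n-BuLi, TMEDA, THF, 0 °C → rt; then 2, −78 °C → rt; H2O quench
Reagents that add atoms: n-butyllithium, [Li]CCCC (its lithium stands in 3; no atom of it stays in 4)
Why: Directed ortho-metalation of veratrole can only occur at the carbon next to a methoxy group, and 1,2-addition of the aryllithium to the non-enolisable aldehyde should give the carbinol, whose central carbon bears two identical aryl groups and is therefore no stereocentre.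

Step 2
Reactants: 4 bis(2,3-dimethoxyphenyl)methanol
Product: 5 bis(2,3-dimethoxyphenyl)methanone (2,2',3,3'-tetramethoxybenzophenone)
Conditions: activated MnO2 (excess), CH2Cl2, reflux
Reagents that add atoms: none
Why: Oxidation of a doubly benzylic, electron-rich secondary alcohol with MnO2 is a standard benzhydrol-to-benzophenone conversion that cannot over-oxidise and leaves the aryl methyl ethers alone.

Step 3
Reactants: 5 bis(2,3-dimethoxyphenyl)methanone
Product: 7 4,5-dihydroxy-9H-xanthen-9-one, via 2,2',3,3'-tetrahydroxybenzophenone 6 (not isolated)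
Conditions: pyridinium chloride (melt, large excess), 200–210 °C, Ar; then H2O
Reagents that add atoms: none
Why: In the melt chloride cleaves all four protonated aryl methyl ethers by SN2 attack on methyl, and at the same temperature one 2-OH adds to the carbonyl-activated C2' of the other ring with loss of water (addition–elimination cyclodehydration of a 2,2'-dihydroxybenzophenone, a classical xanthone synthesis), the 3-OH groups being unable to reach the other ring.

Step 4
Reactants: 7 4,5-dihydroxy-9H-xanthen-9-one
Product: 8 1,3,6,8-tetrabromo-4,5-dihydroxy-9H-xanthen-9-one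
Conditions: Br2 (excess), AcOH, rt → 90 °C
Reagents that add atoms: bromine, BrBr
Why: In this electrophilic aromatic bromination each free OH (C4, C5) is by far the strongest donor of its ring, because O10 is tied up in conjugation with C9=O, and it directs to its ortho (C3, C6) and para (C1, C8) carbons as in the 4,6-dibromination of guaiacol, while C2 and C7 are meta to OH and end up flanked by two bromines, so substitution should stop at four.

Step 5
Reactants: 8 1,3,6,8-tetrabromo-4,5-dihydroxy-9H-xanthen-9-one
Product: 9 1,3,6,8-tetrabromo-4,5-dimethoxy-9H-xanthen-9-one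
Conditions: MeI (excess), K2CO3, DMF, rt → 40 °C
Reagents that add atoms: iodomethane, CI
Why: In this Williamson O-methylation the acidic dibromophenols are fully ionised by K2CO3 and should be alkylated by excess MeI near room temperature faster than the hindered, weakly nucleophilic phenoxides could displace a carbonyl-activated bromine.

Step 6
Reactants: 9 1,3,6,8-tetrabromo-4,5-dimethoxy-9H-xanthen-9-one
Product: 11 1,3,7,9-tetrabromo-4,6-dimethoxy-11H-dibenzo[b,e][1,4]dioxepin-11-one, via Criegee adduct 10 (not isolated)
Conditions: (CF3CO)2O, urea·H2O2 (added in portions), CH2Cl2/CF3CO2H, 0 → 40 °C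
Reagents that add atoms: trifluoroperacetic acid, OOC(=O)C(F)(F)F, made in the flask from urea–hydrogen peroxide, NC(N)=O.OO, and trifluoroacetic anhydride, O=C(OC(=O)C(F)(F)F)C(F)(F)F
Why: Proposed new method: CF3CO2H protonates or strongly hydrogen-bonds the C9 carbonyl of 9, CF3CO3H adds to C9 from the open π face, above the plane in which the two peri bromines lie, and in the resulting Criegee adduct 10 the aryl carbon C9a antiperiplanar to the O–O bond shifts from C9 to the inner peroxide oxygen while CF3CO2H, the best leaving group a common peracid offers, departs. The closest known reaction type is the Baeyer–Villiger oxidation of benzophenones to aryl benzoates and of fluorenone to its six-membered biaryl lactone with the same peracid; it has not been shown on a xanthone, whose carbonyl is weakened by cross-conjugation with the ring oxygen O10, and this is where the risk of the route sits. No ring is closed and no stereocentre is made: the 1,2-shift forms the single new bond, ring B C2–O, and thereby widens the six-membered pyranone to the seven-membered 1,4-dioxepinone. The addition equilibrium should be small but the shift is irreversible, and it is helped by O10, which sits ortho to the migrating carbon and feeds electron density into the phenonium-like transition state. Site selectivity needs no control because the twofold axis of 9 makes C8a and C9a equivalent, and a second insertion is ruled out because the carbonyl of 11 is an ester. Chemoselectivity for C9 over electrophilic hydroxylation of the anisole rings rests on the four bromines, which deactivate both rings and at the same time raise the electrophilicity of C9, and the water-free peracid keeps 11 closed so that no free phenol meets the oxidant.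

Step 7
Reactants: 11 1,3,7,9-tetrabromo-4,6-dimethoxy-11H-dibenzo[b,e][1,4]dioxepin-11-one
Product: 12 4,6-dibromo-2-(3,5-dibromo-2-hydroxy-6-methoxyphenoxy)-3-methoxybenzoic acid
Conditions: LiOH, THF/H2O, 0 °C → rt; then 1 M HCl
Reagents that add atoms: lithium hydroxide, [Li+].[OH-] (its oxygen becomes the second carboxyl oxygen; net addition of water, O)
Why: In this saponification of an aryl ester the seven-membered lactone expels a good leaving group, the dibromophenoxide oxygen on ring B C2, so hydroxide should open it at room temperature despite the two ortho substituents, and because ring A then carries only a carboxylate as acceptor the Smiles rearrangement of the 2-hydroxy diaryl ether should stay silent under these mild conditions.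

Step 8
Reactants: 12 4,6-dibromo-2-(3,5-dibromo-2-hydroxy-6-methoxyphenoxy)-3-methoxybenzoic acid
Product: 13 4,6-dibromo-2-(3,5-dibromo-2-methoxyphenoxy)-3-methoxyphenol (target, CNP0017935.0)
Conditions: Ag2CO3 (10 mol %), AcOH (5 mol %), DMSO, 120 °C, Ar
Reagents that add atoms: none
Why: In this silver-catalysed protodecarboxylation of an ortho-substituted benzoic acid the carboxyl group on ring A C6 is twisted out of conjugation by its two ortho neighbours (Br on C5, aryloxy oxygen on C1), which also stabilise the carbon–silver bond formed on loss of CO2, and protonation then leaves H on C6, while aryl bromides, methyl ethers and the electron-poor phenol should tolerate a catalytic amount of monovalent silver.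

**Compound list**
1 | veratrole (1,2-dimethoxybenzene) | COc1ccccc1OC | starting material
2 | 2,3-dimethoxybenzaldehyde | COc1cccc(C=O)c1OC | starting material
3 | 2,3-dimethoxyphenyllithium | [Li]c1cccc(OC)c1OC | intermediate (not isolated)
4 | bis(2,3-dimethoxyphenyl)methanol | COc1cccc(C(O)c2cccc(OC)c2OC)c1OC | intermediate
5 | bis(2,3-dimethoxyphenyl)methanone (2,2',3,3'-tetramethoxybenzophenone) | COc1cccc(C(=O)c2cccc(OC)c2OC)c1OC | intermediate
6 | 2,2',3,3'-tetrahydroxybenzophenone | Oc1cccc(C(=O)c2cccc(O)c2O)c1O | intermediate (not isolated)
7 | 4,5-dihydroxy-9H-xanthen-9-one | Oc1cccc2C(=O)c3cccc(O)c3Oc12 | intermediate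
8 | 1,3,6,8-tetrabromo-4,5-dihydroxy-9H-xanthen-9-one | Oc1c(Br)cc(Br)c2C(=O)c3c(Br)cc(Br)c(O)c3Oc12 | intermediate
9 | 1,3,6,8-tetrabromo-4,5-dimethoxy-9H-xanthen-9-one | COc1c(Br)cc(Br)c2C(=O)c3c(Br)cc(Br)c(OC)c3Oc12 | intermediate (key-step precursor)
10 | Criegee adduct: 1,3,6,8-tetrabromo-9-hydroxy-4,5-dimethoxy-9H-xanthen-9-yl trifluoroperacetate | COc1c(Br)cc(Br)c2c1Oc1c(OC)c(Br)cc(Br)c1C2(O)OOC(=O)C(F)(F)F | intermediate (not isolated)
11 | 1,3,7,9-tetrabromo-4,6-dimethoxy-11H-dibenzo[b,e][1,4]dioxepin-11-one | COc1c(Br)cc(Br)c2C(=O)Oc3c(Br)cc(Br)c(OC)c3Oc12 | intermediate (key-step product)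
12 | 4,6-dibromo-2-(3,5-dibromo-2-hydroxy-6-methoxyphenoxy)-3-methoxybenzoic acid | COc1c(Br)cc(Br)c(C(=O)O)c1Oc1c(O)c(Br)cc(Br)c1OC | intermediate
13 | 4,6-dibromo-2-(3,5-dibromo-2-methoxyphenoxy)-3-methoxyphenol | COc1c(Br)cc(Br)cc1Oc1c(O)c(Br)cc(Br)c1OC | target

Total step count: 8. Longest linear sequence: 8 steps (from 1 or 2 to 13).

**Steps most likely to fail**

1. **Step 6.** The peracid may add too slowly to the cross-conjugated, peri-flanked carbonyl. In that case 9 is simply returned, or slow electrophilic attack on the rings takes over.
   - The fallback uses known chemistry, sets out from 9 and comes back at 12. Nitrogen is inserted in place of oxygen and exchanged for oxygen afterwards.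
   - A Schmidt reaction (NaN3, conc. H2SO4/CHCl3, 0–40 °C) is a ring expansion known for the parent xanthone. It should turn 9 into the lactam 1,3,7,9-tetrabromo-4,6-dimethoxydibenz[b,f][1,4]oxazepin-11(10H)-one F1, again with no choice of migrating group.
   - Boc2O/DMAP should give the N-Boc lactam F2. LiOH in aqueous THF should open its activated ring carbonyl to the N-Boc amino acid F3, and CF3CO2H should free the amino acid F4.
   - Diazotisation (NaNO2, H2SO4/AcOH, 0 °C) gives the ring B diazonium hydrogen sulfate F5. Sandmeyer-type hydroxylation (Cu2O, Cu(NO3)2, H2O) then places OH on ring B C2 and delivers 12.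
   - Both ortho carbons of ring A are substituted, so a Pschorr-type closure is blocked.

2. **Step 4.** Bromination may stall before both peri positions are filled. Each of them lies ortho to the deactivating carbonyl, the second one builds up peri strain, and the partly brominated material may fall out of solution.
   - The fallback sets out from 7 and comes back at 9. The carbonyl is removed before the halogenation and put back afterwards.
   - BH3·THF (excess, reflux) should reduce 7 to 9H-xanthene-4,5-diol F6. In F6 the OH groups and the C9 methylene both direct to C1/C3 and C6/C8.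
   - Br2 in AcOH/CH2Cl2 (0 °C → rt) should then give 1,3,6,8-tetrabromo-9H-xanthene-4,5-diol F7. MeI/K2CO3 in DMF gives 1,3,6,8-tetrabromo-4,5-dimethoxy-9H-xanthene F8.
   - Oxidation of the doubly benzylic methylene (CrO3, AcOH, 60 °C) restores the carbonyl of 9. Any oxidation at C9 during the bromination goes in the wanted direction.

3. **Step 8.** Loss of CO2 may be sluggish. At 120 °C in DMSO the phenoxide may also migrate ring A between the two oxygens of ring B (Smiles rearrangement), or the phenol may be slowly oxidised by silver.
   - The fallback sets out from 12 and comes back at 13. The carboxyl carbon is removed by Curtius degradation and reductive deamination.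
   - DPPA/Et3N in toluene converts the acid chemoselectively into the acyl azide F9, as is known for salicylic acids with a free OH. At 90 °C F9 rearranges to the isocyanate F10.
   - Aqueous LiOH/THF hydrolyses F10, or its adduct with the neighbouring phenol, to the aminophenol 2-(2-amino-3,5-dibromo-6-methoxyphenoxy)-4,6-dibromo-3-methoxyphenol F11.
   - Diazotisation (NaNO2, H2SO4/AcOH, 0 °C) gives the ring A diazonium hydrogen sulfate F12, and reduction with H3PO2 (cat. Cu2O) leaves H on ring A C6, giving 13.
   - The ortho and para carbons of the phenol are blocked, so azo coupling cannot compete. The fast hydrogen transfer from H3PO2 is meant to outrun capture by the neighbouring OH.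

**Further compounds**
F1 | step 6 | 1,3,7,9-tetrabromo-4,6-dimethoxydibenz[b,f][1,4]oxazepin-11(10H)-one | COc1c(Br)cc(Br)c2C(=O)Nc3c(Br)cc(Br)c(OC)c3Oc12
F2 | step 6 | tert-butyl 1,3,7,9-tetrabromo-4,6-dimethoxy-11-oxodibenz[b,f][1,4]oxazepine-10(11H)-carboxylate (N-Boc lactam) | COc1c(Br)cc(Br)c2C(=O)N(C(=O)OC(C)(C)C)c3c(Br)cc(Br)c(OC)c3Oc12
F3 | step 6 | 4,6-dibromo-2-{3,5-dibromo-2-[(tert-butoxycarbonyl)amino]-6-methoxyphenoxy}-3-methoxybenzoic acid | COc1c(Br)cc(Br)c(C(=O)O)c1Oc1c(NC(=O)OC(C)(C)C)c(Br)cc(Br)c1OC
F4 | step 6 | 2-(2-amino-3,5-dibromo-6-methoxyphenoxy)-4,6-dibromo-3-methoxybenzoic acid | COc1c(Br)cc(Br)c(C(=O)O)c1Oc1c(N)c(Br)cc(Br)c1OC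
F5 | step 6 | 4,6-dibromo-2-(3,5-dibromo-2-carboxy-6-methoxyphenoxy)-3-methoxybenzenediazonium hydrogen sulfate | COc1c(Br)cc(Br)c(C(=O)O)c1Oc1c([N+]#N)c(Br)cc(Br)c1OC.OS(=O)(=O)[O-]
F6 | step 4 | 9H-xanthene-4,5-diol | Oc1cccc2Cc3cccc(O)c3Oc12
F7 | step 4 | 1,3,6,8-tetrabromo-9H-xanthene-4,5-diol | Oc1c(Br)cc(Br)c2Cc3c(Br)cc(Br)c(O)c3Oc12
F8 | step 4 | 1,3,6,8-tetrabromo-4,5-dimethoxy-9H-xanthene | COc1c(Br)cc(Br)c2Cc3c(Br)cc(Br)c(OC)c3Oc12
F9 | step 8 | 4,6-dibromo-2-(3,5-dibromo-2-hydroxy-6-methoxyphenoxy)-3-methoxybenzoyl azide | COc1c(Br)cc(Br)c(C(=O)N=[N+]=[N-])c1Oc1c(O)c(Br)cc(Br)c1OC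
F10 | step 8 | 4,6-dibromo-2-(3,5-dibromo-2-isocyanato-6-methoxyphenoxy)-3-methoxyphenol | COc1c(Br)cc(Br)c(N=C=O)c1Oc1c(O)c(Br)cc(Br)c1OC
F11 | step 8 | 2-(2-amino-3,5-dibromo-6-methoxyphenoxy)-4,6-dibromo-3-methoxyphenol | COc1c(Br)cc(Br)c(N)c1Oc1c(O)c(Br)cc(Br)c1OC
F12 | step 8 | 4,6-dibromo-2-(3,5-dibromo-2-hydroxy-6-methoxyphenoxy)-3-methoxybenzenediazonium hydrogen sulfate | COc1c(Br)cc(Br)c([N+]#N)c1Oc1c(O)c(Br)cc(Br)c1OC.OS(=O)(=O)[O-]
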